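The flask holds 5.0 × 10⁻⁴ M of each mirror substrate against 0.300 mM of coupling partner.

common to all: left-handed substrate 5.0 × 10⁻⁴ M; right-handed substrate 5.0 × 10⁻⁴ M; free catalyst 0.50 µM; stray impurity 0.096 µM
- dusk: coupling partner 0.15 mM; protic impurity 0.10 mM; added ligand 0.73 µM; run made earlier
- spring: coupling partner 0.22 mM; protic impurity 0.10 mM; added ligand 0.73 µM; run made earlier
- winter: coupling partner 0.30 mM; protic impurity 0.10 mM; added ligand 1.1 µM; run made earlier
- flask: coupling partner 0.300 mM; protic impurity 0.100 mM; added ligand 0.73 µM; time 2.5 min

- dusk (time / s: left-handed product / %, right-handed product / %): 10.0: 11.8, 3.9; 20.0: 10.0, 2.7; 30.0: 10.0, 4.5; 50.0: 10.6, 3.9; 80.0: 9.9, 3.9; 90.0: 10.0, 4.3; 120: 11.2, 4.2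
- spring (time / s: left-handed product / %, right-handed product / %): 10.0: 14.0, 7.0; 15.0: 15.3, 6.4; 20.0: 14.8, 3.4; 30.0: 14.9, 7.2; 50.0: 14.9, 5.3; 80.0: 15.0, 6.3; 120: 15.3, 6.4
- winter (time / s: left-handed product / %, right-handed product / %): 25.0: 21.9, 8.9; 50.0: 20.4, 6.5; 80.0: 21.2, 8.5; 90.0: 20.2, 8.3; 120: 20.0, 8.3

(readings scatter by 1 percentage point)

- free catalyst is single-handed; left-handed substrate and right-handed substrate are mirror images of each other, charged as a racemate, each of them at the stated concentration
- an excess is the difference of the two amounts in percent of their sum
- an excess is below zero if the other one leads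

1. excess of left-handed product over right-handed product in the product at 15 s
2. excess of left-handed product over right-handed product in the product at 2.5 min
3. part of the left-handed substrate and right-handed substrate charged together that has reacted at 2.5 min

We build the flask up step by step, as our own reckoning. First the main step: one coupling partner makes one product, and there is less partner than substrate, so the partner is the limiting reagent and product tops out at 30.0 % of the substrates charged.

Next comes the loss. Winter has the flask's partner charge, and its readings average 20.7 % left-handed and 8.10 % right-handed product. So 96.1 % of its partner appears as product, and we guess that the protic impurity took the gap. So we reckon 28.8 % reacted in the flask.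

Then the ligand: winter carries 1.1 µM, but spring, with the flask's 0.73 µM and less partner than winter, shows a product share of 94.9 %, so we keep winter's share.

We carry one number for the split, read from winter as s = 3.03: the selectivity factor, the logarithm of the share of left-handed substrate remaining divided by the logarithm of the share of right-handed substrate remaining. With equal substrates at the start, s gives an excess of 50.4 %. But the left-handed substrate falls faster than the right-handed, so we replace each substrate curve by its mean over the run and multiply s by the ratio of those means. The product ratio becomes 2.56, an excess of 43.8 %. Winter's mean readings, from which s itself came, also give 43.8 %, so this tests the averaging step and no more.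

Spring, with less partner than the flask, already shows 14.0 % left-handed product at 10.0 s, level with its later readings within their scatter, so we reckon the same excess at 15 s and 2.5 min.

The forecast gives an excess of 43 % at 15 s and 43 % at 2.5 min, with 29 % reacted, holding that “the partner is limiting”. Our excess stands above the forecast's.

The flask gives an excess of 44.6 % at 15 s and 44.6 % at 2.5 min, with 28.4 % reacted.

    coupling partner + catalyst intermediate A → free catalyst + left-handed product (k = 9.70 × 10⁶ M⁻¹ s⁻¹)
    free catalyst + left-handed substrate ⇌ catalyst intermediate A (K = 3400 M⁻¹, k = 9.10 × 10⁷ M⁻¹ s⁻¹)
    coupling partner + protic impurity → quenched reagent (k = 930 M⁻¹ s⁻¹)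
    free catalyst + stray impurity → spent catalyst (k = 3.70 × 10⁷ M⁻¹ s⁻¹)
    coupling partner + catalyst intermediate B → free catalyst + right-handed product (k = 3.10 × 10⁶ M⁻¹ s⁻¹)
    free catalyst + added ligand ⇌ idle complex, settled at all times (K = 1.90 × 10⁶ M⁻¹)
    free catalyst + right-handed substrate ⇌ catalyst intermediate B (K = 5100 M⁻¹, k = 3.60 × 10⁶ M⁻¹ s⁻¹)

The flask keeps 59 % of its left-handed and 84 % of its right-handed substrate, which puts s at 3.08. The split moves in the neighbouring flask, which has 7.5 × 10⁻⁵ M of coupling partner and the other charges as in the recipe. Our reckoning gives it 7.21 % reacted, and it shows 7.13 %. Carrying s = 3.03, the ratio is 2.92 and the excess 49.0 %, but the neighbour shows a lower 39.7 %. Its 4.96 % left-handed and 2.14 % right-handed product put s at 2.39.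

All runs were computed from invented constants; noise was put on by code.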